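The chair opened from a one-step world, in which starting material and partner give target and nothing else, and reported that side product B in the beta and eta runs rules this out.

common to all: starting material 0.052 M

|  | partner | remark | time |
|---|---|---|---|
| beta | 0.019 M | run made earlier |  |
| eta | 0.055 M | run made earlier |  |
| dusk | 0.0260 M |  | 2.0 min |
| midnight | 0.0650 M |  | 2.0 min |

- beta (time / s: starting material / %, target / %, side product B / %): 10.0: 93.5, 6.2, 0; 12.0: 92.1, 7.4, 0.8; 20.0: 88.1, 11.9, 0.5; 40.0: 79.8, 16.8, 3.6; 60.0: 73.7, 20.4, 6.0
- eta (time / s: starting material / %, target / %, side product B / %): 10.0: 81.9, 16.9, 0; 12.0: 78.9, 20.1, 0.1; 20.0: 68.6, 28.7, 1.7; 30.0: 58.3, 36.6, 4.6; 50.0: 48.0, 46.8, 5.7; 60.0: 42.6, 50.4, 7.4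

(each reading ± 0.5 percentage points)

- which of these there is most of at the end, counted by the starting material in it, dusk (starting material / side product B / target)
- which of these there is most of at the end, counted by the starting material in it, midnight (starting material / side product B / target)
- the largest of these amounts at the end, in percent of the starting material charged, dusk
- the largest of these amounts at the end, in percent of the starting material charged, midnight

- percentages count the starting material that a species holds: one side product B counts as two
- what was read earlier has a scatter of 0.5 percentage points, one standard deviation
- a reading or a percentage of target counts all its forms, free or not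

The second speaker argued that target is made at a rate proportional to [starting material][partner] and lost at one proportional to [starting material][target], so [starting material] cancels from their ratio. She therefore proposed to carry the crossing ratio, the [target]/[partner] at which target is lost as fast as it is made, a selectivity factor read from the runs. Between the last two beta readings, she said, target lost was 1.2 percentage points and target made 4.8 points, while [target] averaged 0.00967 M and [partner], spent one for one, 0.00808 M. That gives a crossing ratio of 4.79, rough because each reading scatters by 0.5 points.

Ignoring losses, she put the crossing in dusk at 41.4% target, with partner as the limiting reagent. For midnight she got 103%, above the whole charge, so she expected target to lead in midnight and to stay under that ceiling in dusk.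

The forecast named starting material at 52% for dusk, on the ground that “partner runs short”, and target at 68% for midnight.

    starting material + partner → target (k = 0.400 M⁻¹ s⁻¹)
    2 partner → side product A (k = 0.0419 M⁻¹ s⁻¹)
    starting material + target → side product B (k = 0.0883 M⁻¹ s⁻¹)
    crystals ⇌ target, rate k4*(cs4 - [target]) while solid is left; crystals form when [target] > cs4 (solubility = 13.0 mM, k = 1.10 s⁻¹)

Dusk gave starting material at 53.2% and midnight target at 68.1%, as forecast. At the end of dusk, target stood at 31.5% with crystals counted, up from 26.8% at 1.00 min; crystals held 6.47% of that, and with dissolved target, the form in the scheme's loss step, [target]/[partner] was 3.14, below the crossing ratio. The neighbour flask, dusk with 0.021 M of starting material, reached a ratio of 0.912, far below the crossing, and there the leader changes: starting material stood at 41.5% and target at 50.2%.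

Readings and results come from a simulation with made-up constants, noise included.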